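**Target:** (4R)-8-benzoyl-5,7-dihydroxy-6-(3-methylbut-2-en-1-yl)-4-phenylchroman-2-one. The SMILES gives C4 = R (priorities C4a > Ph > C3 > H).

**Retrosynthetic overview**
1. Target ⇒ prenyl bromide + (4R)-8-benzoyl-5,7-dihydroxy-4-phenylchroman-2-one (late C-prenylation; C6 is the only free ring carbon).
2. That lactone ⇒ a monocyclic 2-pyranone acid. The benzene ring (C8–C8a Claisen bond) and the δ-lactone (O1–C2) are both made in one operation by polyketide-type folding.
3. Pyranone acid ⇒ 6-phenacyl-4-hydroxy-2-pyranone + α-bromocinnamaldehyde. An NHC-catalysed Michael/lactonisation sets C4; the enol lactone is hydrolysed in the same flask.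
4. 6-Phenacyl-4-hydroxy-2-pyranone ⇒ triacetic acid lactone + methyl benzoate (dianion acylation).
5. Ring order: transient dihydropyranone (opened again), then benzene ring and dihydrocoumarin lactone together. Both phenyl rings are bought; the pyranone is sacrificed.

**Assumption:** the (5aR,10bS) antipode of the aminoindanol-derived N-mesityl triazolium salt is taken to give 4R. If the first run shows the opposite sense, the commercial (5aS,10bR) salt is used with nothing else changed.

**Step 1**
Reactants: 1 4-hydroxy-6-methyl-2H-pyran-2-one (triacetic acid lactone); 2 methyl benzoate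
Product: 3 4-hydroxy-6-(2-oxo-2-phenylethyl)-2H-pyran-2-one
Conditions: LDA (3.2 equiv), THF, −78 °C; 2, −78 → 0 °C; 1 M HCl
Reagents that add atoms: none
Why: Hauser–Harris dianion acylation (Claisen type): after O-deprotonation a second equivalent of LDA removes a proton from the vinylogous 6-methyl group, this carbanion attacks the ester, and the third equivalent stores the more acidic β-dicarbonyl product as its enolate so that acylation stops at one benzoyl group; no stereocenter is formed.

**Step 2**
Reactants: 3 4-hydroxy-6-(2-oxo-2-phenylethyl)-2H-pyran-2-one; 4 (Z)-2-bromo-3-phenylprop-2-enal (α-bromocinnamaldehyde)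
Product: 6 (3R)-3-[4-hydroxy-2-oxo-6-(2-oxo-2-phenylethyl)-2H-pyran-3-yl]-3-phenylpropanoic acid, via enol lactone 5 (not isolated)
Conditions: (5aR,10bS)-N-mesityl aminoindanol triazolium chloride (10 mol %), Na2CO3 (2.5 equiv), PhMe, 25 °C; then H2O–THF, 25 °C; HCl to pH 2
Reagents that add atoms: water, O
Why: NHC-catalysed [3+3] annulation of a 2-bromoenal with a cyclic 1,3-dicarbonyl C–H acid: carbene addition and loss of bromide give the chiral α,β-unsaturated acyl azolium, the pyranonate of 3 adds through C3 to the β-carbon on the face left open by the aminoindanyl backbone (this sets the stereocenter, R), O-acylation by the 4-oxygen releases the catalyst as enol lactone 5, and aqueous carbonate then hydrolyses only this activated lactone, leaving the 2-pyranone intact.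

**Step 3**
Reactants: 6 (3R)-3-[4-hydroxy-2-oxo-6-(2-oxo-2-phenylethyl)-2H-pyran-3-yl]-3-phenylpropanoic acid
Product: 9 (4R)-8-benzoyl-5,7-dihydroxy-4-phenylchroman-2-one, via triketo ester acid 7 (not isolated), via phloroglucinol acid 8 (not isolated)
Conditions: Mg(OMe)2 (6 equiv), MeOH, 60 °C; 2 M HCl, 0 °C; then TsOH·H2O (10 mol %), MeCN–PhMe, 60 °C
Reagents that add atoms: none
Why: Proposed new method: biomimetic polyketide folding modelled on the Mg(OMe)2-induced Claisen rearrangement of 6-(acylmethyl)-4-hydroxy-2-pyranones to acylphloroglucinols (closest known reaction type, here run on a 3-substituted pyranone carrying its own carboxylate and followed in the same flask by acid lactonisation): methoxide opens the pyranone to the magnesium-chelated triketo ester 7, the doubly activated C8 carbanion closes onto the methyl ester (six-membered Claisen/Dieckmann), the trione aromatises to 8, and acid closes the δ-lactone on the phenol next to the benzoyl group because an aryl ester prefers the less acidic oxygen and leaves the vinylogous-acid para-OH free; the competing aldol mode would create a non-aromatisable quaternary carbon, and the side chain is kept as a carboxylate so that it can neither act as a Dieckmann acceptor nor enolise, which excludes retro-Michael loss of the C4 configuration.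

**Step 4**
Reactants: 9 (4R)-8-benzoyl-5,7-dihydroxy-4-phenylchroman-2-one; 10 1-bromo-3-methylbut-2-ene (prenyl bromide)
Product: 11 (4R)-8-benzoyl-5,7-dihydroxy-6-(3-methylbut-2-en-1-yl)-4-phenylchroman-2-one
Conditions: DBU (1.1 equiv), THF, 0 → 25 °C; AcOH
Reagents that add atoms: none
Why: Base-mediated C-prenylation of an acylphloroglucinol (C-alkylation of a vinylogous β-dicarbonyl enolate): the 5-phenoxide, conjugated with the 8-benzoyl group, is alkylated by the soft allylic bromide at C6, the only unsubstituted ring carbon, and the dienone re-aromatises, while under anhydrous non-nucleophilic conditions the lactone cannot open or migrate (O1 and O5 are too far apart for direct acyl transfer), so lactone position and C4 are retained.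

**Compound list**
1 | 4-hydroxy-6-methyl-2H-pyran-2-one (triacetic acid lactone) | CC1=CC(O)=CC(=O)O1 | starting material
2 | methyl benzoate | COC(=O)c1ccccc1 | starting material
3 | 4-hydroxy-6-(2-oxo-2-phenylethyl)-2H-pyran-2-one | O=C(CC1=CC(O)=CC(=O)O1)c1ccccc1 | intermediate
4 | (Z)-2-bromo-3-phenylprop-2-enal (α-bromocinnamaldehyde) | O=C/C(Br)=C/c1ccccc1 | starting material
5 | (4R)-7-(2-oxo-2-phenylethyl)-4-phenyl-3,4-dihydro-2H,5H-pyrano[4,3-b]pyran-2,5-dione | O=C(CC1=CC2=C(C(=O)O1)[C@@H](c1ccccc1)CC(=O)O2)c1ccccc1 | intermediate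
6 | (3R)-3-[4-hydroxy-2-oxo-6-(2-oxo-2-phenylethyl)-2H-pyran-3-yl]-3-phenylpropanoic acid | O=C(CC1=CC(O)=C(C(=O)O1)[C@@H](c1ccccc1)CC(=O)O)c1ccccc1 | intermediate
7 | (3S)-4-(methoxycarbonyl)-5,7,9-trioxo-3,9-diphenylnonanoic acid (Mg chelate, C4 unspecified; same spatial arrangement at C3 as in 6, the descriptor changes only because C4 is now sp3) | COC(=O)C(C(=O)CC(=O)CC(=O)c1ccccc1)[C@@H](c1ccccc1)CC(=O)O | intermediate
8 | (3R)-3-(3-benzoyl-2,4,6-trihydroxyphenyl)-3-phenylpropanoic acid | O=C(c1ccccc1)c1c(O)cc(O)c(c1O)[C@@H](c1ccccc1)CC(=O)O | intermediate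
9 | (4R)-8-benzoyl-5,7-dihydroxy-4-phenylchroman-2-one | Oc1cc(O)c(C(=O)c2ccccc2)c2c1[C@@H](c1ccccc1)CC(=O)O2 | intermediate
10 | 1-bromo-3-methylbut-2-ene (prenyl bromide) | CC(C)=CCBr | starting material
11 | (4R)-8-benzoyl-5,7-dihydroxy-6-(3-methylbut-2-en-1-yl)-4-phenylchroman-2-one | CC(C)=CCc1c(O)c(C(=O)c2ccccc2)c2c(c1O)[C@@H](c1ccccc1)CC(=O)O2 | target

**Total step count:** 4. **Longest linear sequence:** 4 (1 → 3 → 6 → 9 → 11).

**Steps most likely to fail**

Step 3 (highest risk). The C3-branched pyranone may resist opening or simply re-close. The acid lactonisation may also take the para-oxygen and give the 6-benzoyl lactone isomer; the preference for 9 rests on a thermodynamic argument, not on a precedent. The fallback sets out from 3 and comes back at 9. Mg(OMe)2 in MeOH is applied to 3 itself, the unsubstituted literature-type case, to give 2,4,6-trihydroxybenzophenone F1 (also purchasable). TIPSCl and imidazole silylate its most acidic para-hydroxyl to give [2,6-dihydroxy-4-(triisopropylsilyloxy)phenyl](phenyl)methanone F2. The NHC annulation of step 2 is then run on F2 with 4; because the para-oxygen is blocked, only the hydroxyl next to the benzoyl group can lactonise, giving (4R)-8-benzoyl-7-hydroxy-4-phenyl-5-(triisopropylsilyloxy)chroman-2-one F3. HF·pyridine in THF removes the silyl group to give 9. This builds the arene before the lactone and fixes the lactone position with a blocking group.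

Step 2. The phenacyl CH2 of 3 is a second nucleophilic site, and the ee or sense of induction on this substrate is untested. The fallback sets out from 3 and comes back at 6. Iminium catalysis replaces the acyl azolium: cinnamaldehyde, a diarylprolinol silyl ether (the antipode that gives 4R) and benzoic acid in CH2Cl2 add C3 of 3 to the enal and give the lactol (4R)-2-hydroxy-7-(2-oxo-2-phenylethyl)-4-phenyl-3,4-dihydro-2H,5H-pyrano[4,3-b]pyran-5-one F4. Pinnick oxidation (NaClO2, NaH2PO4, 2-methyl-2-butene, t-BuOH–H2O) of its ring-opened aldehyde tautomer gives 6 directly.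

Step 4. O-alkylation and over-alkylation compete with C6-alkylation. The fallback sets out from 9 and comes back at 11. K2CO3 and prenyl bromide 10 in acetone alkylate the acidic 5-OH to give (4R)-8-benzoyl-7-hydroxy-5-[(3-methylbut-2-en-1-yl)oxy]-4-phenylchroman-2-one F5. Montmorillonite K10 in CH2Cl2 at 0 °C then moves the prenyl group from O5 to C6 by a 1,3-shift (C6 is the only free ortho position), giving 11.

**Further compounds**
F1 | step 3 | 2,4,6-trihydroxybenzophenone | O=C(c1ccccc1)c1c(O)cc(O)cc1O
F2 | step 3 | [2,6-dihydroxy-4-(triisopropylsilyloxy)phenyl](phenyl)methanone | CC(C)[Si](Oc1cc(O)c(C(=O)c2ccccc2)c(O)c1)(C(C)C)C(C)C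
F3 | step 3 | (4R)-8-benzoyl-7-hydroxy-4-phenyl-5-(triisopropylsilyloxy)chroman-2-one | CC(C)[Si](Oc1cc(O)c(C(=O)c2ccccc2)c2c1[C@@H](c1ccccc1)CC(=O)O2)(C(C)C)C(C)C
F4 | step 2 | (4R)-2-hydroxy-7-(2-oxo-2-phenylethyl)-4-phenyl-3,4-dihydro-2H,5H-pyrano[4,3-b]pyran-5-one | O=C(CC1=CC2=C(C(=O)O1)[C@@H](c1ccccc1)CC(O)O2)c1ccccc1
F5 | step 4 | (4R)-8-benzoyl-7-hydroxy-5-[(3-methylbut-2-en-1-yl)oxy]-4-phenylchroman-2-one | CC(C)=CCOc1cc(O)c(C(=O)c2ccccc2)c2c1[C@@H](c1ccccc1)CC(=O)O2
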